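The route rests on opening the tetrahydropyridine ring of the quinolizidine (N, C22, C2, C3, C4, C5) as a formal aza-[4+2]. An N=C22H2 iminium ion is the two-atom unit and the enol of a γ,δ-unsaturated β-keto ester (C2–C5) is the four-atom unit. In one pot a freed tert-alkyl amine on C9, formaldehyde and the tethered enone keto ester give N–C5 (aza-Michael, closes the spiro-piperidine, sets C5) and C22–C2 (Mannich, closes the second ring). The precursor is a monocyclic N-Boc cyclopentylamine carrying the whole chlorodiene side chain; C9, C13 and C14 are relayed from (R)-phenylglycinol. A temporary C3 ketone, β to nitrogen along both ring arms, enables both bonds and leaves later through the enol triflate.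

Key step: step 16

Numbering used: C1 lactone C=O, C2=C3, C4, C5 (NCH), C6–C8, C9 (spiro carbon), C10–C12, C13, C14 (CHCH3), C15=C16, C17 (CHOH), C18=C19(Cl), C20, C21 (OCH2), C22 (NCH2).
Assumption: the SMILES is read literally, i.e. 5R,9S,13R,14S,17R, C15=C16 is Z, and C17 is cis to C20 across C18=C19 (Cl trans to C17, 18E).
Assumption: compounds 1, 2, 10, 16, 21 and 24 are bought. Compound 28 is drawn as its enol tautomer.

Step 1
Reactants: 1 (R)-phenylglycinol; 2 racemic 2-(2-oxocyclopentyl)acetic acid
Product: 3 tricyclic N,O-acetal lactam (9S,13R; phenyl cis to C10)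
Conditions: toluene, reflux, Dean–Stark
Reagents that add atoms: none
Why: Meyers-type cyclodehydration: C13 of 2 epimerises through the enamine, so both enantiomers should funnel into the one tricycle in which both ring fusions are cis and the phenyl group lies cis to the angular C10 methylene, which sets 9S and 13R from the bought stereocentre.

Step 2
Reactants: 3 tricyclic N,O-acetal lactam
Product: 4 C9-allyl bicyclic lactam with N-[(R)-2-hydroxy-1-phenylethyl] group (9S,13R)
Conditions: allylSiMe3, TiCl4, CH2Cl2, −78 °C to rt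
Reagents that add atoms: allyltrimethylsilane C=CC[Si](C)(C)C
Why: Hosomi–Sakurai allylation of the N-acyliminium ion freed by TiCl4: the silane can attack C9 only on the convex face, cis to H13, because a trans-fused bicyclo[3.3.0] lactam is out of reach, so allyl replaces oxygen with retention and fixes the quaternary 9S centre with N cis to C14.

Step 3
Reactants: 4 C9-allyl N-(hydroxyphenylethyl) lactam
Product: 5 (3aR,6aS)-6a-allylhexahydrocyclopenta[b]pyrrol-2(1H)-one
Conditions: Na, NH3(l)/THF/EtOH, −78 °C; NH4Cl
Reagents that add atoms: none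
Why: Dissolving-metal cleavage of the benzylic C–N bond removes the auxiliary, while the isolated terminal alkene and the lactam are not reduced under these conditions.

Step 4
Reactants: 5 NH lactam
Product: 6 N-Boc lactam
Conditions: Boc2O, DMAP, MeCN, rt
Reagents that add atoms: di-tert-butyl dicarbonate CC(C)(C)OC(=O)OC(=O)OC(C)(C)C
Why: DMAP-catalysed N-acylation gives the imide-type lactam, which is more acidic at C14 and is open to hydride attack at C15 later.

Step 5
Reactants: 6 N-Boc lactam
Product: 7 C14-methyl N-Boc lactam (9S,13R,14R)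
Conditions: LiHMDS, THF, −78 °C; MeI
Reagents that add atoms: iodomethane CI
Why: Enolate alkylation: methyl iodide approaches the lactam enolate on the convex face of the cis-bicyclo[3.3.0] system, anti to the C12 methylene on C13, which sets C14 (14R here, called 14S in the target once the CIP rank of C15 drops).

Step 6
Reactants: 7 C14-methyl N-Boc lactam
Product: 8 N-Boc hemiaminal (C15 epimers)
Conditions: LiEt3BH, THF, −78 °C; aq NH4Cl
Reagents that add atoms: none
Why: Partial reduction of an N-Boc lactam with a bulky borohydride stops at the stable hemiaminal, whose new C15 centre is of no consequence, and the carbamate and the alkene are untouched.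

Step 7
Reactants: 8 N-Boc hemiaminal
Product: 9 tert-butyl N-{(1S,2R)-1-allyl-2-[(2R)-but-3-yn-2-yl]cyclopentyl}carbamate
Conditions: Ohira–Bestmann reagent, K2CO3, MeOH, 0 °C to rt
Reagents that add atoms: dimethyl (1-diazo-2-oxopropyl)phosphonate CC(=O)C(=[N+]=[N-])P(=O)(OC)OC
Why: Ohira–Bestmann (Seyferth–Gilbert) homologation of the aldehyde that is in ring–chain equilibrium with the hemiaminal adds C16, and the low stationary aldehyde concentration under mild carbonate base should keep C14 from epimerising.

Step 8
Reactants: 10 oxane-2,4-dione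
Product: 11 4-chloro-5,6-dihydro-2H-pyran-2-one
Conditions: (COCl)2, cat. DMF, CH2Cl2, 0 °C to rt
Reagents that add atoms: oxalyl chloride O=C(Cl)C(=O)Cl
Why: Vilsmeier-type chlorodehydroxylation of the enol of a cyclic 1,3-dicarbonyl compound gives the vinylogous acid chloride, and the six-membered ring forces C17 and C20 to be cis across C18=C19.

Step 9
Reactants: 9 alkynyl carbamate; 11 4-chloro-5,6-dihydro-2H-pyran-2-one
Product: 13 C21-hydroxy C17-ynone (18E), via dilithio alkynyl carbamate 12 (not isolated)
Conditions: n-BuLi (2.05 equiv), THF, −78 °C; 11, −78 °C; aq NH4Cl at −78 °C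
Reagents that add atoms: none
Why: Hard lithium acetylides add 1,2 to lactone carbonyls and the lithium lactolate persists at −78 °C, which blocks a second addition, so ring opening on work-up frees the C21 alcohol and carries the ring-derived alkene geometry over.

Step 10
Reactants: 13 hydroxy ynone
Product: 14 (17S)-propargylic alcohol diol
Conditions: (S)-Alpine-Borane (2 equiv), THF (concentrated), rt; MeCHO; HOCH2CH2NH2
Reagents that add atoms: none
Why: Midland reduction: hydride passes from the pinanyl C–H through a boat-like six-membered transition state with the slim alkynyl arm next to the pinanyl methyl group and the cis-substituted chloroalkenyl arm away from it, so the reagent from (−)-α-pinene should give the 17S carbinol, the arrangement that is called 17R once C15≡C16 has become an alkene.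

Step 11
Reactants: 14 diol
Product: 15 C17,C21-bis-TBS ether
Conditions: TBSCl, imidazole, DMF, rt
Reagents that add atoms: tert-butyldimethylsilyl chloride CC(C)(C)[Si](C)(C)Cl
Why: Standard imidazole-promoted silylation covers both hydroxyl groups in one operation with a group that a single fluoride treatment removes later.

Step 12
Reactants: 16 (E)-3-iodoacrylic acid
Product: 17 (E)-3-iodo-N-methoxy-N-methylacrylamide
Conditions: MeNHOMe·HCl, EDCI·HCl, N-methylmorpholine, CH2Cl2, 0 °C to rt
Reagents that add atoms: N,O-dimethylhydroxylamine hydrochloride CNOC.Cl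
Why: Carbodiimide amidation gives the Weinreb amide and leaves the E-iodoalkene untouched.

Step 13
Reactants: 15 bis-TBS ether; 17 iodo Weinreb amide
Product: 19 (4E)-enamide with C15≡C16 alkyne, via B-alkyl-9-BBN adduct 18 (not isolated)
Conditions: 9-BBN, THF, rt; then 17, Pd(dppf)Cl2, AsPh3, Cs2CO3, DMF/H2O, rt
Reagents that add atoms: none
Why: 9-BBN hydroborates the monosubstituted alkene far faster than the doubly branched internal alkyne or the trisubstituted chloroalkene, and the B-alkyl Suzuki–Miyaura coupling takes place at the C–I bond with retention of the E geometry while the C–Cl bond stays inert.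

Step 14
Reactants: 19 alkynyl enamide
Product: 20 (15Z)-alkenyl enamide (14S,17R)
Conditions: H2 (1 atm), Lindlar catalyst, quinoline, EtOAc, rt
Reagents that add atoms: none
Why: Lindlar semi-hydrogenation adds H2 syn to the only alkyne and sets the 15Z alkene, and the poisoned catalyst should leave the conjugated amide alkene, the chloroalkene and the silyl ethers alone.

Step 15
Reactants: 20 (15Z)-alkenyl enamide; 21 2-(trimethylsilyl)ethyl acetate
Product: 23 N-Boc γ,δ-unsaturated β-keto ester, via lithium enolate 22 (not isolated)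
Conditions: LDA, 21 (3.5 equiv each), THF, −78 °C; then 20, −78 to −40 °C; aq NH4Cl
Reagents that add atoms: none
Why: Crossed Claisen-type acylation: the ester enolate adds 1,2 to the Weinreb amide and the chelated tetrahedral intermediate holds until the quench, which gives the Nazarov-type keto ester, the excess enolate covering the N–H and the acidic product.

Step 16
Reactants: 23 N-Boc γ,δ-unsaturated β-keto ester; 24 formaldehyde
Product: 28 spiro-tricyclic enolised β-keto ester (5R), via free amine 25 (not isolated), via spiro-piperidine 26 (not isolated), via methylene iminium ion 27 (not isolated)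
Conditions: TMSOTf, 2,6-lutidine, CH2Cl2, 0 °C; MeOH; then 37% aq CH2O (1.5 equiv), rt
Reagents that add atoms: none
Why: Silyl-triflate cleavage of the carbamate frees the tert-alkyl amine 25, which adds to the E-enone at C5 (6-exo-trig aza-Michael) to give spiro-piperidine 26; formaldehyde then turns the secondary amine into iminium ion 27, which is captured at C2 by the enol of the β-keto ester (Mannich, 6-endo-trig at the iminium carbon and 6-(enolendo) at the nucleophile). Taken together this is the formal aza-[4+2] (Mannich–Michael) annulation known for Nazarov-type γ,δ-unsaturated β-keto esters and imines, run here with a tethered chain as an amine/formaldehyde/keto ester condensation. C5 is the only lasting new stereocentre: the conjugate addition is reversible and passes through a chair in which the C4 chain and C13 with its branched side chain are equatorial and the unsubstituted C10 methylene is axial, which places C4 cis to C13 (5R). C2 needs no control because 28 is enolised and C2 ends up sp2. The step needs N-attack at C5 only and C–C bond formation at C2 rather than C4; the three-carbon tether makes only the six-membered ring accessible, the doubly activated C2–H is by far the most enolised position, and the Z-alkene, the chloroalkene and the silyl ethers should be inert to a lutidinium-buffered iminium ion.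

Step 17
Reactants: 28 tricyclic enolised β-keto ester
Product: 29 C3 enol triflate
Conditions: NaH, PhNTf2, THF, 0 °C to rt
Reagents that add atoms: N-phenylbis(trifluoromethanesulfonimide) O=S(=O)(N(c1ccccc1)S(=O)(=O)C(F)(F)F)C(F)(F)F
Why: O-sulfonylation of the sodium enolate of the β-keto ester with a mild triflyl donor that does not attack the tertiary amine fixes the C2=C3 double bond in place.

Step 18
Reactants: 29 enol triflate
Product: 30 C2=C3 enoate 2-(trimethylsilyl)ethyl ester
Conditions: Pd(OAc)2, PPh3, HCO2H, Et3N, DMF, 60 °C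
Reagents that add atoms: none
Why: Palladium-catalysed formate reduction of the electron-poor vinyl triflate (oxidative addition, decarboxylation to Pd–H, reductive elimination) replaces OTf by H, and the far less reactive C–Cl bond is left alone.

Step 19
Reactants: 30 enoate silyl-protected ester
Product: 31 dihydroxy seco acid
Conditions: TBAF, THF, 0 °C to rt; aq NH4Cl
Reagents that add atoms: none
Why: Fluoride removes both TBS ethers and fragments the 2-(trimethylsilyl)ethyl ester in the same operation, under conditions that spare the acid-sensitive bis-allylic alcohol.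

Step 20
Reactants: 31 dihydroxy seco acid
Product: 32 target macrolactone CNP0129639.4
Conditions: MNBA, DMAP, CH2Cl2 (about 1 mM, slow addition), rt
Reagents that add atoms: none
Why: Shiina macrolactonisation under high dilution: the mixed anhydride should acylate the primary C21 alcohol (15-membered ring) in preference to the hindered secondary C17 alcohol, whose acylation would need a strained 11-membered ring.

Compound list
1 | (R)-phenylglycinol | N[C@@H](CO)c1ccccc1 | starting material
2 | 2-(2-oxocyclopentyl)acetic acid (racemic) | O=C(O)CC1CCCC1=O | starting material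
3 | tricyclic N,O-acetal lactam (9S,13R, auxiliary carbon R) | O=C1C[C@H]2CCC[C@]23OC[C@@H](c4ccccc4)N13 | intermediate
4 | C9-allyl lactam with N-[(R)-2-hydroxy-1-phenylethyl] group | C=CC[C@@]12CCC[C@@H]1CC(=O)N2[C@@H](CO)c1ccccc1 | intermediate
5 | (3aR,6aS)-6a-allylhexahydrocyclopenta[b]pyrrol-2(1H)-one | C=CC[C@@]12CCC[C@@H]1CC(=O)N2 | intermediate
6 | N-Boc lactam | C=CC[C@@]12CCC[C@@H]1CC(=O)N2C(=O)OC(C)(C)C | intermediate
7 | C14-methyl N-Boc lactam (9S,13R,14R) | C=CC[C@@]12CCC[C@@H]1[C@@H](C)C(=O)N2C(=O)OC(C)(C)C | intermediate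
8 | N-Boc hemiaminal (C15 epimers) | C=CC[C@@]12CCC[C@@H]1[C@@H](C)C(O)N2C(=O)OC(C)(C)C | intermediate
9 | tert-butyl N-{(1S,2R)-1-allyl-2-[(2R)-but-3-yn-2-yl]cyclopentyl}carbamate | C#C[C@H](C)[C@H]1CCC[C@@]1(CC=C)NC(=O)OC(C)(C)C | intermediate
10 | oxane-2,4-dione | O=C1CC(=O)CCO1 | starting material
11 | 4-chloro-5,6-dihydro-2H-pyran-2-one | O=C1C=C(Cl)CCO1 | intermediate
12 | C,N-dilithio derivative of 9 | [Li]C#C[C@H](C)[C@H]1CCC[C@@]1(CC=C)N([Li])C(=O)OC(C)(C)C | intermediate
13 | C21-hydroxy C17-ynone (18E) | OCC/C(Cl)=C\C(=O)C#C[C@H](C)[C@H]1CCC[C@@]1(CC=C)NC(=O)OC(C)(C)C | intermediate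
14 | (17S)-propargylic alcohol diol | OCC/C(Cl)=C\[C@H](O)C#C[C@H](C)[C@H]1CCC[C@@]1(CC=C)NC(=O)OC(C)(C)C | intermediate
15 | C17,C21-bis-TBS ether | CC(C)(C)[Si](C)(C)OCC/C(Cl)=C\[C@H](O[Si](C)(C)C(C)(C)C)C#C[C@H](C)[C@H]1CCC[C@@]1(CC=C)NC(=O)OC(C)(C)C | intermediate
16 | (E)-3-iodoacrylic acid | OC(=O)/C=C/I | starting material
17 | (E)-3-iodo-N-methoxy-N-methylacrylamide | CON(C)C(=O)/C=C/I | intermediate
18 | B-alkyl-9-BBN adduct of 15 (boron on C6) | CC(C)(C)[Si](C)(C)OCC/C(Cl)=C\[C@H](O[Si](C)(C)C(C)(C)C)C#C[C@H](C)[C@H]1CCC[C@@]1(CCCB2C3CCCC2CCC3)NC(=O)OC(C)(C)C | intermediate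
19 | (4E)-Weinreb enamide with C15≡C16 alkyne | CC(C)(C)[Si](C)(C)OCC/C(Cl)=C\[C@H](O[Si](C)(C)C(C)(C)C)C#C[C@H](C)[C@H]1CCC[C@@]1(CCC/C=C/C(=O)N(C)OC)NC(=O)OC(C)(C)C | intermediate
20 | (4E,15Z)-Weinreb enamide (14S,17R) | CC(C)(C)[Si](C)(C)OCC/C(Cl)=C\[C@H](O[Si](C)(C)C(C)(C)C)/C=C\[C@H](C)[C@H]1CCC[C@@]1(CCC/C=C/C(=O)N(C)OC)NC(=O)OC(C)(C)C | intermediate
21 | 2-(trimethylsilyl)ethyl acetate | CC(=O)OCC[Si](C)(C)C | starting material
22 | lithium enolate of 21 | C=C(O[Li])OCC[Si](C)(C)C | intermediate
23 | N-Boc γ,δ-unsaturated β-keto 2-(trimethylsilyl)ethyl ester | CC(C)(C)[Si](C)(C)OCC/C(Cl)=C\[C@H](O[Si](C)(C)C(C)(C)C)/C=C\[C@H](C)[C@H]1CCC[C@@]1(CCC/C=C/C(=O)CC(=O)OCC[Si](C)(C)C)NC(=O)OC(C)(C)C | intermediate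
24 | formaldehyde | C=O | starting material
25 | free C9 amine of 23 | CC(C)(C)[Si](C)(C)OCC/C(Cl)=C\[C@H](O[Si](C)(C)C(C)(C)C)/C=C\[C@H](C)[C@H]1CCC[C@@]1(CCC/C=C/C(=O)CC(=O)OCC[Si](C)(C)C)N | intermediate
26 | spiro-piperidine β-keto ester (5R) | CC(C)(C)[Si](C)(C)OCC/C(Cl)=C\[C@H](O[Si](C)(C)C(C)(C)C)/C=C\[C@H](C)[C@H]1CCC[C@]12CCC[C@H](CC(=O)CC(=O)OCC[Si](C)(C)C)N2 | intermediate
27 | N-methylene iminium ion of 26 | CC(C)(C)[Si](C)(C)OCC/C(Cl)=C\[C@H](O[Si](C)(C)C(C)(C)C)/C=C\[C@H](C)[C@H]1CCC[C@]12CCC[C@H](CC(=O)CC(=O)OCC[Si](C)(C)C)[N+]2=C | intermediate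
28 | spiro-tricyclic β-keto ester, enol form (5R,9S,13R,14S,17R) | CC(C)(C)[Si](C)(C)OCC/C(Cl)=C\[C@H](O[Si](C)(C)C(C)(C)C)/C=C\[C@H](C)[C@H]1CCC[C@]12CCC[C@@H]3CC(O)=C(C(=O)OCC[Si](C)(C)C)CN23 | intermediate
29 | C3 enol triflate | CC(C)(C)[Si](C)(C)OCC/C(Cl)=C\[C@H](O[Si](C)(C)C(C)(C)C)/C=C\[C@H](C)[C@H]1CCC[C@]12CCC[C@@H]3CC(OS(=O)(=O)C(F)(F)F)=C(C(=O)OCC[Si](C)(C)C)CN23 | intermediate
30 | C2=C3 enoate 2-(trimethylsilyl)ethyl ester | CC(C)(C)[Si](C)(C)OCC/C(Cl)=C\[C@H](O[Si](C)(C)C(C)(C)C)/C=C\[C@H](C)[C@H]1CCC[C@]12CCC[C@@H]3CC=C(C(=O)OCC[Si](C)(C)C)CN23 | intermediate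
31 | dihydroxy seco acid | OCC/C(Cl)=C\[C@H](O)/C=C\[C@H](C)[C@H]1CCC[C@]12CCC[C@@H]3CC=C(C(=O)O)CN23 | intermediate
32 | target macrolactone CNP0129639.4 | C[C@H]1/C=C\[C@@H](O)/C=C(/Cl)CCOC(=O)C2=CC[C@H]3CCC[C@]4(CCC[C@H]14)N3C2 | target

Total step count: 20. Longest linear sequence: 18 (steps 1–7, 9–11, 13–20).

Steps most likely to fail

Step 16. The conjugate addition may run ahead under kinetic control with poor facial selectivity at C5. The free amino enone may oligomerise before the second ring closes, or the allylic silyl ether may ionise during carbamate cleavage.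
The fallback sets out from 23 and comes back at 28. It masks the enone before the amine is freed, so that both ring bonds arise in a true pericyclic event.
- TBSOTf/2,6-lutidine turns 23 into the silyl carbamate and the (2Z,4E)-3-silyloxy-2,4-dienoate, and methanolysis of the carbamate gives amino silyloxydiene F1.
- The camphorsulfonate salt of F1 with aqueous formaldehyde gives the N-methylene iminium ion, which undergoes an intramolecular aza-Diels–Alder reaction through the same chair-like tether to silyl enol ether cycloadduct F2 (C2 epimers).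
- Acetic acid in wet THF cleaves the enol ether only and returns to 28.

Step 10. Hydride transfer to a cross-conjugated, cis-substituted ketone may be slow. Dissociation of the reagent to 9-BBN would then erode the facial selectivity and attack the allyl group, and ring–chain tautomerism of 13 to its lactol would slow the reduction further.
The fallback sets out from 9 and comes back at 15. It makes C17 by catalytic asymmetric C–C bond formation instead of reduction, which also bypasses step 9.
- Commercial 4-(tert-butyldimethylsilyloxy)but-1-yne F3 is iodochlorinated with ICl (anti addition) to (E)-chloroiodoalkene F4.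
- Palladium-catalysed formylation (CO, Bu3SnH, Pd(PPh3)4) with retention gives (E)-3-chloro-5-silyloxypent-2-enal F5.
- Zinc–ProPhenol-catalysed alkynylation of this enal with 9 (Me2Zn, toluene, the ligand antipode that delivers the 17S carbinol) gives mono-TBS propargylic alcohol F6, and silylation with TBSCl returns to 15.

Step 20. Competing acylation at the free C17 alcohol, oligomerisation of the zwitterionic seco acid, or an unfavourable ring conformation may divert the closure.
The fallback sets out from 30 and comes back at 32. It differentiates the two alcohols.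
- PPTS in MeOH cleaves only the primary silyl ether to give C21 alcohol F7.
- TASF at 0 °C fragments the 2-(trimethylsilyl)ethyl ester faster than it touches the secondary TBS ether, which gives C17-silylated seco acid F8.
- Carbodiimide/DMAP·HCl macrolactonisation gives C17-silylated macrolactone F9, and HF·pyridine gives 32.

Further compounds
F1 | step 16 | amino (2Z,4E)-3-(TBS-oxy)-2,4-dienoate | CC(C)(C)[Si](C)(C)OCC/C(Cl)=C\[C@H](O[Si](C)(C)C(C)(C)C)/C=C\[C@H](C)[C@H]1CCC[C@@]1(CCC/C=C/C(O[Si](C)(C)C(C)(C)C)=C/C(=O)OCC[Si](C)(C)C)N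
F2 | step 16 | aza-Diels–Alder silyl enol ether cycloadduct (C2 epimers) | CC(C)(C)[Si](C)(C)OCC/C(Cl)=C\[C@H](O[Si](C)(C)C(C)(C)C)/C=C\[C@H](C)[C@H]1CCC[C@]12CCC[C@@H]3C=C(O[Si](C)(C)C(C)(C)C)C(C(=O)OCC[Si](C)(C)C)CN23
F3 | step 10 | 4-(tert-butyldimethylsilyloxy)but-1-yne | C#CCCO[Si](C)(C)C(C)(C)C
F4 | step 10 | (E)-tert-butyl[(3-chloro-4-iodobut-3-en-1-yl)oxy]dimethylsilane | CC(C)(C)[Si](C)(C)OCC/C(Cl)=C\I
F5 | step 10 | (E)-5-(tert-butyldimethylsilyloxy)-3-chloropent-2-enal | CC(C)(C)[Si](C)(C)OCC/C(Cl)=C\C=O
F6 | step 10 | (17S)-propargylic alcohol, C21 TBS ether | CC(C)(C)[Si](C)(C)OCC/C(Cl)=C\[C@H](O)C#C[C@H](C)[C@H]1CCC[C@@]1(CC=C)NC(=O)OC(C)(C)C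
F7 | step 20 | C21 alcohol, C17 TBS ether, 2-(trimethylsilyl)ethyl ester | OCC/C(Cl)=C\[C@H](O[Si](C)(C)C(C)(C)C)/C=C\[C@H](C)[C@H]1CCC[C@]12CCC[C@@H]3CC=C(C(=O)OCC[Si](C)(C)C)CN23
F8 | step 20 | C17-TBS seco acid | OCC/C(Cl)=C\[C@H](O[Si](C)(C)C(C)(C)C)/C=C\[C@H](C)[C@H]1CCC[C@]12CCC[C@@H]3CC=C(C(=O)O)CN23
F9 | step 20 | C17-TBS macrolactone | C[C@H]1/C=C\[C@@H](O[Si](C)(C)C(C)(C)C)/C=C(/Cl)CCOC(=O)C2=CC[C@H]3CCC[C@]4(CCC[C@H]14)N3C2
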